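**Plan**
- Retrosynthesis: the acetate, the free phenol and the ketone are unmasked last. The arene is traced back to a methyl resorcylate that carries one extra ester carbon on the ring carbon next to the side chain; this carbon is later lost as CO2.
- Enabling feature: the benzene ring has oxygen on both carbons meta to the benzylic carbon C1 (C2 of the chain bears the acetate, C8 is the ketone). This is the folding pattern of a tetraketide, so the ring is cut between the ring carbon that carries C1 and its ester-bearing neighbour, giving a linear 3,5,7-triketo ester.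
- The triketo ester is cut at C6–C7 into the trianion of methyl 3,5-dioxohexanoate and a C14 Weinreb amide. The amide is cut at its C2–C3 bond (Meldrum's acid) and at the ketone–pentyl bond (pentyl Grignard and pimelate half-ester chloride).
- Forward: C12 keto ester, C14 β-keto ester, C20 triketo ester, then the only ring closes by aldol aromatization. O-methylation, decarboxylation, deprotection and acetylation follow.
- Stereochemistry: the single (R) carbinol centre comes from Noyori hydrogenation of the β-keto ester with RuCl2[(R)-BINAP] and is carried through unchanged.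

Key step: step 10

Assumption: the stereocentre of the target (carbinol carbon C2 of the tridecyl chain) is (R), as read from the SMILES. Polycarbonyl compounds are drawn as keto tautomers although they exist largely as enols.

**Step 1**
Reactants: 1 7-ethoxy-7-oxoheptanoic acid
Product: 2 ethyl 7-chloro-7-oxoheptanoate
Conditions: (COCl)2, DMF (cat.), CH2Cl2, 0 → 23 °C; concentrate
Reagents that add atoms: oxalyl chloride, ClC(=O)C(=O)Cl
Why: Acid chloride formation with oxalyl chloride under DMF catalysis converts only the free acid, leaves the ethyl ester untouched and gives only gaseous by-products.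

**Step 2**
Reactants: 2 ethyl 7-chloro-7-oxoheptanoate; 3 1-bromopentane
Product: 5 ethyl 7-oxododecanoate, via pentylmagnesium bromide 4 (not isolated)
Conditions: 3, Mg, THF, 23–40 °C; then add to 2, Fe(acac)3 (3 mol %), THF, −78 °C
Reagents that add atoms: none
Why: Iron-catalysed acylation of a Grignard reagent with an acid chloride is much faster at −78 °C than addition to the ester or to the ketone formed, so the pentyl ketone should result without tertiary alcohol.

**Step 3**
Reactants: 5 ethyl 7-oxododecanoate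
Product: 6 7-oxododecanoic acid
Conditions: LiOH·H2O, THF–H2O (3:1), 23 °C; then 1 M HCl
Reagents that add atoms: lithium hydroxide, [Li+].[OH-]
Why: Ester saponification at room temperature; the dialkyl ketone is inert to aqueous LiOH.

**Step 4**
Reactants: 6 7-oxododecanoic acid; 7 Meldrum's acid (2,2-dimethyl-1,3-dioxane-4,6-dione)
Product: 9 methyl 3,9-dioxotetradecanoate, via acyl Meldrum's acid 8 (not isolated)
Conditions: DCC, DMAP, CH2Cl2, 0 → 23 °C; filter; then MeOH, reflux
Reagents that add atoms: methanol, CO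
Why: Carbodiimide-mediated C-acylation of Meldrum's acid followed by methanolysis (the Meldrum's acid β-keto ester synthesis) works because the acyl Meldrum's acid loses acetone and CO2 on heating to an acylketene that methanol traps.

**Step 5**
Reactants: 9 methyl 3,9-dioxotetradecanoate
Product: 10 methyl (3R)-3-hydroxy-9-oxotetradecanoate
Conditions: H2 (50 bar), RuCl2[(R)-BINAP] (0.5 mol %), MeOH, 50 °C
Reagents that add atoms: none
Why: Noyori asymmetric hydrogenation: only the chelating β-keto ester binds the BINAP–ruthenium catalyst, and the (R)-ligand delivers hydrogen in the same facial sense that turns methyl acetoacetate into (R)-3-hydroxybutanoate, so the (3R)-alcohol is expected while the isolated C9 ketone is not reduced.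

**Step 6**
Reactants: 10 methyl (3R)-3-hydroxy-9-oxotetradecanoate
Product: 11 methyl (3R)-3-hydroxy-8-(2-pentyl-1,3-dioxolan-2-yl)octanoate
Conditions: ethylene glycol, PPTS (cat.), benzene, reflux, Dean–Stark
Reagents that add atoms: ethylene glycol, OCCO
Why: Acid-catalysed ketalization with azeotropic removal of water (dioxolane formation); the weak acid PPTS is chosen so that the β-hydroxy ester neither dehydrates nor transesterifies.

**Step 7**
Reactants: 11 methyl (3R)-3-hydroxy-8-(2-pentyl-1,3-dioxolan-2-yl)octanoate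
Product: 12 methyl (3R)-8-(2-pentyl-1,3-dioxolan-2-yl)-3-(triisopropylsilyloxy)octanoate
Conditions: TIPSOTf, 2,6-lutidine, CH2Cl2, −78 → 0 °C
Reagents that add atoms: triisopropylsilyl trifluoromethanesulfonate, CC(C)[Si](OS(=O)(=O)C(F)(F)F)(C(C)C)C(C)C
Why: Silylation of a secondary alcohol with a silyl triflate and a hindered pyridine base; the buffered, cold conditions keep the dioxolane closed, and the bulky silyl group is chosen to resist base and oxygen-to-oxygen migration later.

**Step 8**
Reactants: 12 methyl (3R)-8-(2-pentyl-1,3-dioxolan-2-yl)-3-(triisopropylsilyloxy)octanoate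
Product: 13 (3R)-N-methoxy-N-methyl-8-(2-pentyl-1,3-dioxolan-2-yl)-3-(triisopropylsilyloxy)octanamide
Conditions: MeNHOMe·HCl, iPrMgCl, THF, −20 → 0 °C
Reagents that add atoms: N,O-dimethylhydroxylamine hydrochloride, CNOC.Cl
Why: Weinreb amidation of an ester with the chloromagnesium amide of N,O-dimethylhydroxylamine; the low temperature and the non-nucleophilic Grignard base avoid β-elimination of the silyloxy group.

**Step 9**
Reactants: 13 (3R)-N-methoxy-N-methyl-8-(2-pentyl-1,3-dioxolan-2-yl)-3-(triisopropylsilyloxy)octanamide; 14 methyl 3,5-dioxohexanoate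
Product: 16 methyl (9R)-3,5,7-trioxo-14-(2-pentyl-1,3-dioxolan-2-yl)-9-(triisopropylsilyloxy)tetradecanoate, via trilithiated diketo ester 15 (not isolated)
Conditions: 14 (2 equiv), LiN(iPr)2 (6.2 equiv), THF, −78 → 0 °C; then 13, −78 → 0 °C; AcOH, −78 °C
Reagents that add atoms: none
Why: γ-Acylation of a β-dicarbonyl polyanion: the last-formed terminal carbanion of the trianion is its most nucleophilic site and the N-methoxy-N-methylamide stops at the ketone oxidation level; the cyclization-prone product is worked up cold and used without chromatography.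

**Step 10**
Reactants: 16 methyl (9R)-3,5,7-trioxo-14-(2-pentyl-1,3-dioxolan-2-yl)-9-(triisopropylsilyloxy)tetradecanoate
Product: 18 methyl 2,4-dihydroxy-6-[(2R)-7-(2-pentyl-1,3-dioxolan-2-yl)-2-(triisopropylsilyloxy)heptyl]benzoate, via cyclic aldol adduct 17 (not isolated)
Conditions: aq. KHCO3/K2CO3 buffer (pH ≈ 9.5), MeOH–THF, 23 °C
Reagents that add atoms: none
Why: In the buffered protic medium the triketo ester exists as rapidly exchanging anions; the C2 carbanion, stabilized by the ester and the 3-ketone, adds to the 7-carbonyl, the cyclic aldol 17 loses water by E1cB and the 3- and 5-carbonyls tautomerize to phenols, which makes the sequence irreversible (intramolecular aldol condensation–aromatization, the known base-induced cyclization of 3,5,7-triketo esters to resorcylates). The benzene ring closes in a 6-(enolendo)-exo-trig mode by forming the bond between chain C2 and C7, that is between the ester-bearing ring carbon and the ring carbon that carries the side chain. No stereocentre is created, since all ring carbons end up sp2 and the C9 centre is a spectator. The selectivity needed is aldol closure of C2 onto the ketone over Claisen closure of C6 onto the ester and over oxygen cyclization to pyranones: towards a stabilized carbanion in water–methanol a ketone is far more electrophilic than an ester, Claisen closure needs the more highly charged anions made by strong aprotic base, and pyranone formation needs acid or dehydrating conditions, all of which the buffer avoids. The β-silyloxy group should survive because the C8 hydrogens are those of a simple ketone and many orders of magnitude less acidic than those at C2, C4 and C6, so no enolate forms towards C8 at this pH, and after aromatization C8 is an unactivated benzylic methylene.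

**Step 11**
Reactants: 18 methyl 2,4-dihydroxy-6-[(2R)-7-(2-pentyl-1,3-dioxolan-2-yl)-2-(triisopropylsilyloxy)heptyl]benzoate
Product: 19 methyl 2-hydroxy-4-methoxy-6-[(2R)-7-(2-pentyl-1,3-dioxolan-2-yl)-2-(triisopropylsilyloxy)heptyl]benzoate
Conditions: MeI (1.1 equiv), K2CO3, acetone, 23 °C
Reagents that add atoms: iodomethane, CI
Why: Williamson ether synthesis under weak base: the 2-hydroxyl is tied up in a hydrogen bond to the ester carbonyl and is the less acidic and less nucleophilic one, so one equivalent of iodomethane should alkylate only the 4-hydroxyl.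

**Step 12**
Reactants: 19 methyl 2-hydroxy-4-methoxy-6-[(2R)-7-(2-pentyl-1,3-dioxolan-2-yl)-2-(triisopropylsilyloxy)heptyl]benzoate
Product: 22 (12R)-13-(3-hydroxy-5-methoxyphenyl)-12-(triisopropylsilyloxy)tridecan-6-one, via ketal acid 20 (not isolated), via keto acid 21 (not isolated)
Conditions: KOH, EtOH–H2O (1:1), reflux; then 1 M HCl, THF, 23 °C; then toluene, 110 °C
Reagents that add atoms: water, O
Why: Saponification of the salicylate ester, acid hydrolysis of the dioxolane and thermal protodecarboxylation of the electron-rich salicylic acid (ipso protonation ortho and para to the two ring oxygens, as for orsellinic-type acids) follow one another, and the secondary triisopropylsilyl ether should tolerate all three stages.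

**Step 13**
Reactants: 22 (12R)-13-(3-hydroxy-5-methoxyphenyl)-12-(triisopropylsilyloxy)tridecan-6-one
Product: 23 (12R)-12-hydroxy-13-(3-hydroxy-5-methoxyphenyl)tridecan-6-one
Conditions: Bu4NF, THF, 23 °C; H2O
Reagents that add atoms: none
Why: Fluoride-induced desilylation, driven by the strong Si–F bond, frees the secondary alcohol without touching the ketone or the aryl methyl ether.

**Step 14**
Reactants: 23 (12R)-12-hydroxy-13-(3-hydroxy-5-methoxyphenyl)tridecan-6-one
Product: 24 3-[(2R)-2-acetoxy-8-oxotridecyl]-5-methoxyphenyl acetate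
Conditions: Ac2O, pyridine, DMAP (cat.), CH2Cl2, 23 °C
Reagents that add atoms: acetic anhydride, CC(=O)OC(C)=O
Why: DMAP-catalysed acetylation (nucleophilic catalysis) esterifies both the phenol and the secondary alcohol, the latter with retention because the C–O bond is not broken.

**Step 15**
Reactants: 24 3-[(2R)-2-acetoxy-8-oxotridecyl]-5-methoxyphenyl acetate
Product: 25 (2R)-1-(3-hydroxy-5-methoxyphenyl)-8-oxotridecan-2-yl acetate
Conditions: K2CO3 (0.2 equiv), MeOH, 0 °C
Reagents that add atoms: none
Why: Base-catalysed transesterification (Zemplén-type methanolysis) is much faster for the aryl acetate, whose phenoxide is the better leaving group, than for the secondary alkyl acetate, so short exposure at 0 °C should unmask only the phenol.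

**Compound list**
1 | 7-ethoxy-7-oxoheptanoic acid (pimelic acid monoethyl ester) | CCOC(=O)CCCCCC(=O)O | starting material
2 | ethyl 7-chloro-7-oxoheptanoate | CCOC(=O)CCCCCC(=O)Cl | intermediate
3 | 1-bromopentane | CCCCCBr | starting material
4 | pentylmagnesium bromide (not isolated) | CCCCC[Mg]Br | intermediate
5 | ethyl 7-oxododecanoate | CCCCCC(=O)CCCCCC(=O)OCC | intermediate
6 | 7-oxododecanoic acid | CCCCCC(=O)CCCCCC(=O)O | intermediate
7 | Meldrum's acid (2,2-dimethyl-1,3-dioxane-4,6-dione) | CC1(C)OC(=O)CC(=O)O1 | starting material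
8 | 5-(1-hydroxy-7-oxododecylidene)-2,2-dimethyl-1,3-dioxane-4,6-dione (acyl Meldrum's acid, not isolated) | CCCCCC(=O)CCCCCC(O)=C1C(=O)OC(C)(C)OC1=O | intermediate
9 | methyl 3,9-dioxotetradecanoate | CCCCCC(=O)CCCCCC(=O)CC(=O)OC | intermediate
10 | methyl (3R)-3-hydroxy-9-oxotetradecanoate | CCCCCC(=O)CCCCC[C@H](CC(=O)OC)O | intermediate
11 | methyl (3R)-3-hydroxy-8-(2-pentyl-1,3-dioxolan-2-yl)octanoate | CCCCCC1(CCCCC[C@H](CC(=O)OC)O)OCCO1 | intermediate
12 | methyl (3R)-8-(2-pentyl-1,3-dioxolan-2-yl)-3-(triisopropylsilyloxy)octanoate | CCCCCC1(CCCCC[C@H](CC(=O)OC)O[Si](C(C)C)(C(C)C)C(C)C)OCCO1 | intermediate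
13 | (3R)-N-methoxy-N-methyl-8-(2-pentyl-1,3-dioxolan-2-yl)-3-(triisopropylsilyloxy)octanamide | CCCCCC1(CCCCC[C@H](CC(=O)N(C)OC)O[Si](C(C)C)(C(C)C)C(C)C)OCCO1 | intermediate
14 | methyl 3,5-dioxohexanoate | COC(=O)CC(=O)CC(C)=O | starting material
15 | trilithium trianion of methyl 3,5-dioxohexanoate (not isolated) | [Li+].[Li+].[Li+].[CH2-]C(=O)[CH-]C(=O)[CH-]C(=O)OC | intermediate
16 | methyl (9R)-3,5,7-trioxo-14-(2-pentyl-1,3-dioxolan-2-yl)-9-(triisopropylsilyloxy)tetradecanoate | COC(=O)CC(=O)CC(=O)CC(=O)C[C@@H](CCCCCC1(CCCCC)OCCO1)O[Si](C(C)C)(C(C)C)C(C)C | intermediate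
17 | methyl 2-hydroxy-4,6-dioxo-2-[(2R)-7-(2-pentyl-1,3-dioxolan-2-yl)-2-(triisopropylsilyloxy)heptyl]cyclohexane-1-carboxylate (cyclic aldol adduct, ring centres undefined, not isolated) | COC(=O)C1C(=O)CC(=O)CC1(O)C[C@@H](CCCCCC2(CCCCC)OCCO2)O[Si](C(C)C)(C(C)C)C(C)C | intermediate
18 | methyl 2,4-dihydroxy-6-[(2R)-7-(2-pentyl-1,3-dioxolan-2-yl)-2-(triisopropylsilyloxy)heptyl]benzoate | CCCCCC1(CCCCC[C@H](Cc2cc(O)cc(O)c2C(=O)OC)O[Si](C(C)C)(C(C)C)C(C)C)OCCO1 | intermediate
19 | methyl 2-hydroxy-4-methoxy-6-[(2R)-7-(2-pentyl-1,3-dioxolan-2-yl)-2-(triisopropylsilyloxy)heptyl]benzoate | CCCCCC1(CCCCC[C@H](Cc2cc(OC)cc(O)c2C(=O)OC)O[Si](C(C)C)(C(C)C)C(C)C)OCCO1 | intermediate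
20 | 2-hydroxy-4-methoxy-6-[(2R)-7-(2-pentyl-1,3-dioxolan-2-yl)-2-(triisopropylsilyloxy)heptyl]benzoic acid (ketal acid, formed as its potassium salt, not isolated) | CCCCCC1(CCCCC[C@H](Cc2cc(OC)cc(O)c2C(=O)O)O[Si](C(C)C)(C(C)C)C(C)C)OCCO1 | intermediate
21 | 2-hydroxy-4-methoxy-6-[(2R)-8-oxo-2-(triisopropylsilyloxy)tridecyl]benzoic acid (keto acid, not isolated) | CCCCCC(=O)CCCCC[C@H](Cc1cc(OC)cc(O)c1C(=O)O)O[Si](C(C)C)(C(C)C)C(C)C | intermediate
22 | (12R)-13-(3-hydroxy-5-methoxyphenyl)-12-(triisopropylsilyloxy)tridecan-6-one | CCCCCC(=O)CCCCC[C@H](Cc1cc(O)cc(OC)c1)O[Si](C(C)C)(C(C)C)C(C)C | intermediate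
23 | (12R)-12-hydroxy-13-(3-hydroxy-5-methoxyphenyl)tridecan-6-one | CCCCCC(=O)CCCCC[C@H](Cc1cc(O)cc(OC)c1)O | intermediate
24 | 3-[(2R)-2-acetoxy-8-oxotridecyl]-5-methoxyphenyl acetate | CCCCCC(=O)CCCCC[C@H](Cc1cc(OC(C)=O)cc(OC)c1)OC(C)=O | intermediate
25 | (2R)-1-(3-hydroxy-5-methoxyphenyl)-8-oxotridecan-2-yl acetate | CCCCCC(=O)CCCCC[C@H](Cc1cc(O)cc(OC)c1)OC(C)=O | target

**Step count**
Total: 15 steps. Longest linear sequence: 15 steps (1 to 25).

**Steps most likely to fail**

Step 9. The trianion may act as a base instead of a nucleophile, removing a proton next to the amide carbonyl with subsequent loss of the silyloxy group, or it may add too slowly to the β-branched amide. The fallback replaces acylation by aldol addition and oxidation. It sets out from 13, which iBu2AlH (THF, −78 °C) should reduce to (3R)-8-(2-pentyl-1,3-dioxolan-2-yl)-3-(triisopropylsilyloxy)octanal F1. Trianion 15 should add to this aldehyde at −78 °C to give methyl (9R)-7-hydroxy-3,5-dioxo-14-(2-pentyl-1,3-dioxolan-2-yl)-9-(triisopropylsilyloxy)tetradecanoate F2 as a mixture at C7. Oxidation of the carbinol with Dess–Martin periodinane (1.1 equiv, NaHCO3, CH2Cl2, 0 °C) comes back to the route at 16.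

Step 10. The ring may close in the wrong sense (C6 onto the ester carbonyl, or an enol oxygen onto a carbonyl to give pyranones), or the silyloxy group may be eliminated before the ring closes. The fallback ties the ester and the 3-oxygen into a 1,3-dioxin-4-one, so that no ester is open to Claisen or pyranone closure while the same ring bond is made. It sets out from 13. The dilithium dianion of 2,2-dimethyl-6-(2-oxopropyl)-4H-1,3-dioxin-4-one F3 (from commercial 2,2,6-trimethyl-4H-1,3-dioxin-4-one, LiN(SiMe3)2 and acetyl chloride) is acylated with 13 to give 2,2-dimethyl-6-[(6R)-2,4-dioxo-11-(2-pentyl-1,3-dioxolan-2-yl)-6-(triisopropylsilyloxy)undecyl]-4H-1,3-dioxin-4-one F4. Et3N in CH2Cl2 at 23 °C should bring about aldol aromatization (dioxinone C5 onto the remote ketone) to 7-hydroxy-2,2-dimethyl-5-[(2R)-7-(2-pentyl-1,3-dioxolan-2-yl)-2-(triisopropylsilyloxy)heptyl]-4H-1,3-benzodioxin-4-one F5. Its only free hydroxyl is methylated (MeI, K2CO3, acetone) to 7-methoxy-2,2-dimethyl-5-[(2R)-7-(2-pentyl-1,3-dioxolan-2-yl)-2-(triisopropylsilyloxy)heptyl]-4H-1,3-benzodioxin-4-one F6. KOH in aqueous dioxane opens the acylal with loss of acetone, and the route is rejoined at acid 20, which is taken through the acid and thermal stages of step 12.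

Step 12. Hydrolysis of the doubly ortho-substituted, hydrogen-bonded ester may stay incomplete, and forcing the alkali may erode the silyl ether or the aryl methyl ether. The fallback carries a benzyl ester through the key step so that the acid is released by hydrogenolysis under neutral conditions. It sets out from 13. Benzyl 3,5-dioxohexanoate F7 (from commercial benzyl acetoacetate by dianion formation with NaH then BuLi and acylation with N-methoxy-N-methylacetamide) is converted to its trianion with LiN(iPr)2 and acylated with 13 as in step 9, giving benzyl (9R)-3,5,7-trioxo-14-(2-pentyl-1,3-dioxolan-2-yl)-9-(triisopropylsilyloxy)tetradecanoate F8. The buffered aldol aromatization of step 10 should give benzyl 2,4-dihydroxy-6-[(2R)-7-(2-pentyl-1,3-dioxolan-2-yl)-2-(triisopropylsilyloxy)heptyl]benzoate F9, and MeI with K2CO3 in acetone should give benzyl 2-hydroxy-4-methoxy-6-[(2R)-7-(2-pentyl-1,3-dioxolan-2-yl)-2-(triisopropylsilyloxy)heptyl]benzoate F10. Hydrogenolysis (H2, Pd/C with 10% Pd on carbon, EtOAc, 23 °C) cleaves the benzyl ester with loss of toluene, and the route is rejoined at acid 20.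

**Further compounds**
F1 | step 9 | (3R)-8-(2-pentyl-1,3-dioxolan-2-yl)-3-(triisopropylsilyloxy)octanal | CCCCCC1(CCCCC[C@H](CC=O)O[Si](C(C)C)(C(C)C)C(C)C)OCCO1
F2 | step 9 | methyl (9R)-7-hydroxy-3,5-dioxo-14-(2-pentyl-1,3-dioxolan-2-yl)-9-(triisopropylsilyloxy)tetradecanoate | COC(=O)CC(=O)CC(=O)CC(O)C[C@@H](CCCCCC1(CCCCC)OCCO1)O[Si](C(C)C)(C(C)C)C(C)C
F3 | step 10 | 2,2-dimethyl-6-(2-oxopropyl)-4H-1,3-dioxin-4-one | CC(=O)CC1=CC(=O)OC(C)(C)O1
F4 | step 10 | 2,2-dimethyl-6-[(6R)-2,4-dioxo-11-(2-pentyl-1,3-dioxolan-2-yl)-6-(triisopropylsilyloxy)undecyl]-4H-1,3-dioxin-4-one | CC1(C)OC(=O)C=C(CC(=O)CC(=O)C[C@@H](CCCCCC2(CCCCC)OCCO2)O[Si](C(C)C)(C(C)C)C(C)C)O1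
F5 | step 10 | 7-hydroxy-2,2-dimethyl-5-[(2R)-7-(2-pentyl-1,3-dioxolan-2-yl)-2-(triisopropylsilyloxy)heptyl]-4H-1,3-benzodioxin-4-one | CC1(C)OC(=O)c2c(C[C@@H](CCCCCC3(CCCCC)OCCO3)O[Si](C(C)C)(C(C)C)C(C)C)cc(O)cc2O1
F6 | step 10 | 7-methoxy-2,2-dimethyl-5-[(2R)-7-(2-pentyl-1,3-dioxolan-2-yl)-2-(triisopropylsilyloxy)heptyl]-4H-1,3-benzodioxin-4-one | CC1(C)OC(=O)c2c(C[C@@H](CCCCCC3(CCCCC)OCCO3)O[Si](C(C)C)(C(C)C)C(C)C)cc(OC)cc2O1
F7 | step 12 | benzyl 3,5-dioxohexanoate | CC(=O)CC(=O)CC(=O)OCc1ccccc1
F8 | step 12 | benzyl (9R)-3,5,7-trioxo-14-(2-pentyl-1,3-dioxolan-2-yl)-9-(triisopropylsilyloxy)tetradecanoate | O=C(CC(=O)CC(=O)CC(=O)C[C@@H](CCCCCC1(CCCCC)OCCO1)O[Si](C(C)C)(C(C)C)C(C)C)OCc2ccccc2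
F9 | step 12 | benzyl 2,4-dihydroxy-6-[(2R)-7-(2-pentyl-1,3-dioxolan-2-yl)-2-(triisopropylsilyloxy)heptyl]benzoate | CCCCCC1(CCCCC[C@H](Cc2cc(O)cc(O)c2C(=O)OCc3ccccc3)O[Si](C(C)C)(C(C)C)C(C)C)OCCO1
F10 | step 12 | benzyl 2-hydroxy-4-methoxy-6-[(2R)-7-(2-pentyl-1,3-dioxolan-2-yl)-2-(triisopropylsilyloxy)heptyl]benzoate | CCCCCC1(CCCCC[C@H](Cc2cc(OC)cc(O)c2C(=O)OCc3ccccc3)O[Si](C(C)C)(C(C)C)C(C)C)OCCO1
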